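Readings and results are simulated on assumed constants; the scatter is artificial.

A share that climbs tempts us to call the lesser product the parent of the greater.

| setting | Thursday's | Wednesday's | flask |
|---|---|---|---|
| substrate | 0.56 M | 0.88 M | 0.40 M |
| remark | run made earlier | run made earlier |  |
| time |  |  | 2.5 d |

| run | time / h | isomer of the product A / % | target / % |
|---|---|---|---|
| Thursday's | 10.0 | 16.7 | 8.6 |
| Thursday's | 20.0 | 18.5 | 5.3 |
| Thursday's | 30.0 | 22.9 | 3.9 |
| Thursday's | 40.0 | 20.4 | 5.0 |
| Thursday's | 50.0 | 18.6 | 4.4 |
| Wednesday's | 4.00 | 8.8 | 11.7 |
| Wednesday's | 8.00 | 14.1 | 9.1 |
| Wednesday's | 15.0 | 20.5 | 6.4 |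
| Wednesday's | 25.0 | 20.6 | 5.4 |
| Wednesday's | 50.0 | 17.5 | 3.7 |

(each reading ± 1 percentage point)

1. share of isomer of the product A in isomer of the product A plus target at 20 min
2. share of isomer of the product A in isomer of the product A plus target at 4.0 h
3. share of isomer of the product A in isomer of the product A plus target at 2.5 d
4. which of isomer of the product A and target there is more of at 2.5 d

- what was read earlier has a scatter of 1 percentage point, one standard deviation

In Wednesday's run, isomer of the product A overtakes target between 4.00 h and 8.00 h, and interpolating their difference gives 5.47 h. This is the level time, the moment at which c(isomer of the product A) equals c(target). Thursday's first share, 66.0% at 10.0 h, lies between Wednesday's 60.8% at 8.00 h and 76.2% at 15.0 h, so these two charges show no clear difference at that stage, and we assume the level time unchanged in the flask at 0.40 M.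

Two extremes pass through that time. If target is the parent of isomer of the product A, the share starts from nothing and stays small at 20 min. If both form side by side from substrate (kinetic control) while target drains away, c(isomer of the product A)/c(target) starts above zero. Its growth need not be steady: Wednesday's ratio rose by a factor of 2.06 from 4.00 h to 8.00 h, and by 2.07 over the longer stretch to 15.0 h. As a rough assumption, we let the ratio grow before 4.00 h at the pace of Wednesday's first two readings; carried back to 20 min, it is 0.388, a share of 27.9%.

The readings lean to the second extreme. On Wednesday, isomer of the product A gained 8.8% in the first interval and 5.3 percentage points in the next, although target had to rise from nothing in the first. So we commit to about 27.9% at 20 min and Wednesday's 42.9% at 4.0 h. We also expect isomer of the product A to lead at 2.5 d, far beyond the level time.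

The forecast reads “target forming first, then relaxing to its isomer A”. It gives 4% (1% to 10%), 39% (30% to 47%) and 81% (75% to 87%), with isomer of the product A ahead. At 20 min it stands lower than our reckoning.

The flask gives 26.4%, 45.3% and 78.1%, with isomer of the product A at 17.5% against target at 4.92%.

    substrate ⇌ target (K = 5.00, k = 2.50 × 10⁻⁵ /s)
    substrate ⇌ isomer of the product A (K = 2.90, k = 8.20 × 10⁻⁶ /s)
    target ⇌ isomer of the product B (K = 16.0, k = 1.50 × 10⁻⁴ /s)

In the flask, substrate was making target and isomer of the product A side by side while target passed on to isomer of the product B, and at 0.250 d substrate stood at 49.9% and isomer of the product B at 27.3%. By 1.25 d substrate was down to 5.27% and isomer of the product B stood at 69.1%. The flask reached its level time at 0.210 d, where we had carried 5.47 h. The neighbour at 0.24 M, read at 4.0 h, before the level time, showed a share of 45.3%.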